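Target 18 ⇐ acidolysis of di-tert-butyl ester 17 ⇐ Yamaguchi acylation of 6β-alcohol 14 with octatrienoic acid 15; 14 ⇐ CBS reduction run as a kinetic resolution of racemic ketone 13 ⇐ α-face hydrogenation of bicyclic ketone 12, which sets C8 and C9 cis.
Key disconnection 12 ⇒ acyclic triene 9: C5–C10 by thermal disrotatory 6π electrocyclisation (ring B first), then C2–C3 by ring-closing metathesis of the two alkenyl arms that the electrocyclisation places on neighbouring carbons (ring A second), in one flask.
Enabling feature: ring B carries oxygen on C6 next to ring-fusion atom C5 and carboxyls on C8 and C9 next to ring-fusion atom C10, so C5=C6(OSi)–C7=C8(CO2R)–C9(CO2R)=C10 is a push–pull 2-silyloxy-hexatriene-dicarboxylate whose two termini are the ring-fusion carbons, each already bearing its ring A arm (gem-dimethyl/vinyl on C5; methyl and allyl on C10).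
Triene 9 ⇐ Stille coupling (C8–C9) of silyloxy-dienyl triflate 6 (mesityl oxide, vinyl cuprate, oxalate Claisen, triflation, silylation) with α-stannyl enoate 8 (syn-allylcupration of tert-butyl but-2-ynoate).
Key step: step 7

Remark: ring atoms are numbered as in drimane (C1–C10; C11 is the carboxyl carbon on C9, C12 the one on C8); compounds 10–13 are racemic and their SMILES show the enantiomer that step 9 carries forward; 1, 3, 7 and 15 are taken as commercial.

Step 1
Reactants: 1 mesityl oxide (4-methylpent-3-en-2-one)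
Product: 2 4,4-dimethylhex-5-en-2-one
Conditions: vinylmagnesium bromide (1.3 equiv), CuI (10 mol %), THF, −30 → 0 °C; aq. NH4Cl
Reagents that add atoms: vinylmagnesium bromide, C=C[Mg]Br
Why: Copper-catalysed conjugate (1,4-) addition of the vinyl Grignard reagent to the β,β-disubstituted enone builds the quaternary gem-dimethyl carbon C4 together with its vinyl arm (C3); no stereocenter is formed.

Step 2
Reactants: 2 4,4-dimethylhex-5-en-2-one; 3 di-tert-butyl oxalate
Product: 4 tert-butyl (2Z)-2-hydroxy-6,6-dimethyl-4-oxoocta-2,7-dienoate (enol form of the 2,4-dioxo ester)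
Conditions: LiHMDS (1.1 equiv), THF, −78 °C; then 3, −78 → 20 °C; aq. HCl
Reagents that add atoms: none
Why: Crossed Claisen condensation: the kinetic enolate on the methyl side (the CH2 next to the quaternary carbon is shielded) acylates the non-enolisable oxalate, and the product should rest as the hydrogen-bonded (Z)-enol, which already holds C5–C8 and C12.

Step 3
Reactants: 4 tert-butyl (2Z)-2-hydroxy-6,6-dimethyl-4-oxoocta-2,7-dienoate
Product: 5 tert-butyl (2Z)-6,6-dimethyl-4-oxo-2-(trifluoromethanesulfonyloxy)octa-2,7-dienoate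
Conditions: Tf2O (1.1 equiv), i-Pr2NEt (1.3 equiv), CH2Cl2, −78 °C
Reagents that add atoms: trifluoromethanesulfonic anhydride, O=S(=O)(OS(=O)(=O)C(F)(F)F)C(F)(F)F
Why: O-Triflation of the enol oxygen next to the ester (the enol oxygen of the resting tautomer) should give the vinylogous acyl triflate with the (Z) geometry of the chelated enol, so that the group entering later at C8 ends cis to the C6 acyl group.

Step 4
Reactants: 5 tert-butyl (2Z)-6,6-dimethyl-4-oxo-2-(trifluoromethanesulfonyloxy)octa-2,7-dienoate
Product: 6 tert-butyl (2Z,4Z)-4-(tert-butyldimethylsilyloxy)-6,6-dimethyl-2-(trifluoromethanesulfonyloxy)octa-2,4,7-trienoate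
Conditions: TBSOTf (1.2 equiv), Et3N (2 equiv), CH2Cl2, −78 → 0 °C
Reagents that add atoms: tert-butyldimethylsilyl trifluoromethanesulfonate, CC(C)(C)[Si](C)(C)OS(=O)(=O)C(F)(F)F
Why: Soft enolisation (silyl triflate/amine) can only remove a C5 proton because C7 is sp2, and should give the cross-conjugated (Z)-silyl enol ether with the bulky quaternary group trans to C7; masking the ketone here also means that no free dienone, which could scramble alkene geometry by oxa-6π closure and reopening, ever exists.

Step 5
Reactants: 7 tert-butyl but-2-ynoate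
Product: 8 tert-butyl (2Z)-3-methyl-2-(tributylstannyl)hexa-2,5-dienoate
Conditions: allylmagnesium bromide (1.2 equiv), CuBr·SMe2 (1.2 equiv), THF, −78 °C; then 7, −78 °C; then Bu3SnCl (1.3 equiv), −78 → −30 °C
Reagents that add atoms: allylmagnesium bromide, C=CC[Mg]Br; tributyltin chloride, CCCC[Sn](Cl)(CCCC)CCCC
Why: syn-Carbocupration of the ynoate puts allyl on the β-carbon cis to copper, and stannylation of the vinylcopper with retention should give the (Z)-α-stannyl enoate, which fixes the C9=C10 geometry (allyl cis to tin, methyl cis to the ester).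

Step 6
Reactants: 6 tert-butyl (2Z,4Z)-4-(tert-butyldimethylsilyloxy)-6,6-dimethyl-2-(trifluoromethanesulfonyloxy)octa-2,4,7-trienoate; 8 tert-butyl (2Z)-3-methyl-2-(tributylstannyl)hexa-2,5-dienoate
Product: 9 di-tert-butyl (2E,3E)-2-(pent-4-en-2-ylidene)-3-[(2Z)-2-(tert-butyldimethylsilyloxy)-4,4-dimethylhexa-2,5-dien-1-ylidene]butanedioate
Conditions: Pd2(dba)3 (5 mol %), P(2-furyl)3 (20 mol %), CuI (20 mol %), LiCl (3 equiv), NMP, 20 °C; product kept cold
Reagents that add atoms: none
Why: Copper-assisted Stille cross-coupling of vinyl triflate and vinylstannane forms the C8–C9 single bond with retention at both sp2 carbons, so the triene should have C6 cis to C9, the allyl group on the inner side and the methyl group on the outer side of the terminus C10.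

Step 7
Reactants: 9 di-tert-butyl (2E,3E)-2-(pent-4-en-2-ylidene)-3-[(2Z)-2-(tert-butyldimethylsilyloxy)-4,4-dimethylhexa-2,5-dien-1-ylidene]butanedioate
Product: 12 rac-di-tert-butyl (4aS,8aS)-5,5,8a-trimethyl-4-oxo-3,4,4a,5,8,8a-hexahydronaphthalene-1,2-dicarboxylate, via electrocyclised silyl enol ether 10 (not isolated), via bicyclic silyl dienol ether 11 (not isolated)
Conditions: second-generation Hoveyda–Grubbs catalyst [RuCl2(H2IMes)(=CH-C6H4-2-OiPr)] (5 mol %), PhMe (5 mM), 80 °C; then 0.5 M aq. HCl, THF, 0 °C
Reagents that add atoms: none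
Why: At 80 °C the push–pull triene C5=C6(OTBS)–C7=C8(CO2tBu)–C9(CO2tBu)=C10 should close by thermal disrotatory 6π electrocyclisation (enol-ether terminus C5 onto enoate terminus C10) to cyclohexadiene 10, and only then are the vinyl arm on C4 and the allyl arm on C10 close enough for the ruthenium carbene to close ring A by ring-closing metathesis between C2 and C3 with loss of ethene; cold dilute acid then unmasks the C6 ketone by protonation at C7. The closest known reaction types are the thermal 6π closure of 2-silyloxy hexatrienes and of bis(alkylidene)succinates, and RCM to cyclohexenes flanked by quaternary carbons. Ring B closes in the electrocyclic mode (all six ring atoms come from the triene, new σ bond C5–C10), ring A in the metathesis mode (six-membered ring, new C2=C3 bond). C5 and C10 are set together by the disrotatory rule from the alkene geometries: the outer groups (C4 on C5, methyl on C10) end cis, so H-5 and the C10 methyl are trans and the decalin is trans-fused, as the racemate. The step needs periselectivity (6π before a [1,7]-hydrogen shift from the inner allylic CH2, secured by the donor/acceptor pattern that lowers the 6π barrier), chemoselectivity of the carbene for the two terminal monosubstituted alkenes (all others are tri- or tetrasubstituted, and ring closure before the electrocyclisation would need a ten-membered ring) and a configurationally stable C5 (no base, only brief cold acid).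

Step 8
Reactants: 12 rac-di-tert-butyl (4aS,8aS)-5,5,8a-trimethyl-4-oxo-3,4,4a,5,8,8a-hexahydronaphthalene-1,2-dicarboxylate
Product: 13 rac-di-tert-butyl (1S,2S,4aS,8aS)-5,5,8a-trimethyl-4-oxodecahydronaphthalene-1,2-dicarboxylate
Conditions: H2 (50 bar), 10% Pd/C, EtOAc, 40 °C
Reagents that add atoms: none
Why: Heterogeneous hydrogenation should add H2 to the disubstituted C2=C3 bond and to the tetrasubstituted, ester-activated C8=C9 bond from the α-face, opposite to the axial C10 methyl group, so that C8 and C9 are set together as the cis (8β,9β) diester.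

Step 9
Reactants: 13 rac-di-tert-butyl (1S,2S,4aS,8aS)-5,5,8a-trimethyl-4-oxodecahydronaphthalene-1,2-dicarboxylate
Product: 14 di-tert-butyl (1S,2S,4R,4aS,8aS)-4-hydroxy-5,5,8a-trimethyldecahydronaphthalene-1,2-dicarboxylate
Conditions: (S)-Me-CBS oxazaborolidine (0.2 equiv), BH3·SMe2 (0.6 equiv), PhMe, −20 °C, stopped near half conversion; MeOH
Reagents that add atoms: none
Why: Corey–Bakshi–Shibata reduction run as a kinetic resolution: hydride goes to the α-face that the substrate itself exposes (the β-face is blocked by the axial methyl groups on C4 and C10 and by the axial C8 ester), and this face is matched with the (S)-catalyst only in the (5S,10S)-ketone, which should give the 6β (6R) alcohol while the mirror-image ketone is left behind.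

Step 10
Reactants: 14 di-tert-butyl (1S,2S,4R,4aS,8aS)-4-hydroxy-5,5,8a-trimethyldecahydronaphthalene-1,2-dicarboxylate; 15 (2E,4E,6E)-octa-2,4,6-trienoic acid
Product: 17 di-tert-butyl (1S,2S,4R,4aS,8aS)-5,5,8a-trimethyl-4-{[(2E,4E,6E)-octa-2,4,6-trienoyl]oxy}decahydronaphthalene-1,2-dicarboxylate, via mixed anhydride 16 (not isolated)
Conditions: 15, 2,4,6-trichlorobenzoyl chloride (1.5 equiv), Et3N (2 equiv), THF, 20 °C; then 14, DMAP (2 equiv), PhMe, 60 °C
Reagents that add atoms: none
Why: Yamaguchi esterification: the mixed anhydride acylates DMAP and the acylpyridinium should be reactive enough to esterify the hindered axial 6β-alcohol, while the tert-butyl esters prevent lactonisation onto the syn-axial C8 carboxyl; no stereocenter is touched.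

Step 11
Reactants: 17 di-tert-butyl (1S,2S,4R,4aS,8aS)-5,5,8a-trimethyl-4-{[(2E,4E,6E)-octa-2,4,6-trienoyl]oxy}decahydronaphthalene-1,2-dicarboxylate
Product: 18 (1S,2S,4R,4aS,8aS)-5,5,8a-trimethyl-4-{[(2E,4E,6E)-octa-2,4,6-trienoyl]oxy}decahydronaphthalene-1,2-dicarboxylic acid (CNP0462207.1)
Conditions: CF3CO2H/CH2Cl2 (1:4), 0 → 20 °C
Reagents that add atoms: none
Why: Acidolysis of the two tert-butyl esters (loss of isobutene via the tert-butyl cation) should free the diacid under conditions that neither cleave the trienoate nor epimerise C8 or C9.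

Compound list
1 | mesityl oxide (4-methylpent-3-en-2-one) | CC(C)=CC(C)=O | starting material
2 | 4,4-dimethylhex-5-en-2-one | CC(=O)CC(C)(C)C=C | intermediate
3 | di-tert-butyl oxalate | CC(C)(C)OC(=O)C(=O)OC(C)(C)C | starting material
4 | tert-butyl (2Z)-2-hydroxy-6,6-dimethyl-4-oxoocta-2,7-dienoate | C=CC(C)(C)CC(=O)/C=C(\O)C(=O)OC(C)(C)C | intermediate
5 | tert-butyl (2Z)-6,6-dimethyl-4-oxo-2-(trifluoromethanesulfonyloxy)octa-2,7-dienoate | C=CC(C)(C)CC(=O)/C=C(\OS(=O)(=O)C(F)(F)F)C(=O)OC(C)(C)C | intermediate
6 | tert-butyl (2Z,4Z)-4-(tert-butyldimethylsilyloxy)-6,6-dimethyl-2-(trifluoromethanesulfonyloxy)octa-2,4,7-trienoate | C=CC(C)(C)/C=C(\O[Si](C)(C)C(C)(C)C)/C=C(\OS(=O)(=O)C(F)(F)F)C(=O)OC(C)(C)C | intermediate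
7 | tert-butyl but-2-ynoate | CC#CC(=O)OC(C)(C)C | starting material
8 | tert-butyl (2Z)-3-methyl-2-(tributylstannyl)hexa-2,5-dienoate | C=CC/C(C)=C(\[Sn](CCCC)(CCCC)CCCC)C(=O)OC(C)(C)C | intermediate
9 | di-tert-butyl (2E,3E)-2-(pent-4-en-2-ylidene)-3-[(2Z)-2-(tert-butyldimethylsilyloxy)-4,4-dimethylhexa-2,5-dien-1-ylidene]butanedioate | C/C(CC=C)=C(\C(=O)OC(C)(C)C)/C(C(=O)OC(C)(C)C)=C\C(O[Si](C)(C)C(C)(C)C)=C\C(C)(C)C=C | intermediate
10 | rac-di-tert-butyl (5S,6S)-4-(tert-butyldimethylsilyloxy)-6-methyl-5-(2-methylbut-3-en-2-yl)-6-(prop-2-en-1-yl)cyclohexa-1,3-diene-1,2-dicarboxylate (methyl cis to the 2-methylbut-3-en-2-yl group) | CC(C)(C)[Si](C)(C)OC1=CC(C(=O)OC(C)(C)C)=C(C(=O)OC(C)(C)C)[C@@](C)(CC=C)[C@@H]1C(C)(C)C=C | intermediate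
11 | rac-di-tert-butyl (4aS,8aS)-4-(tert-butyldimethylsilyloxy)-5,5,8a-trimethyl-4a,5,8,8a-tetrahydronaphthalene-1,2-dicarboxylate (trans-fused) | CC(C)(C)[Si](C)(C)OC1=CC(C(=O)OC(C)(C)C)=C(C(=O)OC(C)(C)C)[C@@]2(C)CC=CC(C)(C)[C@H]12 | intermediate
12 | rac-di-tert-butyl (4aS,8aS)-5,5,8a-trimethyl-4-oxo-3,4,4a,5,8,8a-hexahydronaphthalene-1,2-dicarboxylate | O=C1CC(C(=O)OC(C)(C)C)=C(C(=O)OC(C)(C)C)[C@@]2(C)CC=CC(C)(C)[C@H]12 | intermediate
13 | rac-di-tert-butyl (1S,2S,4aS,8aS)-5,5,8a-trimethyl-4-oxodecahydronaphthalene-1,2-dicarboxylate | O=C1C[C@H](C(=O)OC(C)(C)C)[C@H](C(=O)OC(C)(C)C)[C@@]2(C)CCCC(C)(C)[C@H]12 | intermediate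
14 | di-tert-butyl (1S,2S,4R,4aS,8aS)-4-hydroxy-5,5,8a-trimethyldecahydronaphthalene-1,2-dicarboxylate | O[C@@H]1C[C@H](C(=O)OC(C)(C)C)[C@H](C(=O)OC(C)(C)C)[C@@]2(C)CCCC(C)(C)[C@H]12 | intermediate
15 | (2E,4E,6E)-octa-2,4,6-trienoic acid | C/C=C/C=C/C=C/C(=O)O | starting material
16 | (2E,4E,6E)-octa-2,4,6-trienoic 2,4,6-trichlorobenzoic anhydride | C/C=C/C=C/C=C/C(=O)OC(=O)c1c(Cl)cc(Cl)cc1Cl | intermediate
17 | di-tert-butyl (1S,2S,4R,4aS,8aS)-5,5,8a-trimethyl-4-{[(2E,4E,6E)-octa-2,4,6-trienoyl]oxy}decahydronaphthalene-1,2-dicarboxylate | C/C=C/C=C/C=C/C(=O)O[C@@H]1C[C@H](C(=O)OC(C)(C)C)[C@H](C(=O)OC(C)(C)C)[C@@]2(C)CCCC(C)(C)[C@H]12 | intermediate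
18 | (1S,2S,4R,4aS,8aS)-5,5,8a-trimethyl-4-{[(2E,4E,6E)-octa-2,4,6-trienoyl]oxy}decahydronaphthalene-1,2-dicarboxylic acid (CNP0462207.1) | C/C=C/C=C/C=C/C(=O)O[C@@H]1C[C@H](C(=O)O)[C@H](C(=O)O)[C@@]2(C)CCCC(C)(C)[C@H]12 | target

Total step count: 11. Longest linear sequence: 10 steps (steps 1–4 and 6–11, from mesityl oxide).

Steps most likely to fail

Step 7. What may go wrong is a [1,7]-hydrogen shift from the inner allylic CH2 overtaking the electrocyclisation, or decay of the ruthenium carbene and intermolecular metathesis before ring B has formed. The fallback splits the cascade into two known operations and sets out from 9. Dimethylaluminium chloride Me2AlCl (1.2 equiv) in CH2Cl2 at −78 → −20 °C should promote the closure as a Lewis-acid-assisted 6π electrocyclisation (an intramolecular Mukaiyama–Michael addition in its polar limit), far below the temperature of the hydrogen shift. Aqueous acidic work-up should then give the monocyclic keto diester F1. A separate ring-closing metathesis of F1 with the same ruthenium catalyst (CH2Cl2, 40 °C) comes back to the route at 12.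

Step 6. What may go wrong is transmetallation of the tetrasubstituted α-stannyl enoate being so slow that protodestannylation and homocoupling overtake the cross-coupling, or the product electrocyclising during a long reaction. The fallback reverses the roles of the partners and leaves palladium out of the bond-forming step; it sets out from 7 and 6. The vinylcopper made from 7 as in step 5 is quenched with I2 instead of the tin chloride to give the α-iodo enoate F2. Triflate 6 is converted with hexamethylditin, Pd(PPh3)4 and LiCl (THF, 60 °C) into the dienyl trimethylstannane F3. F2 and F3 are then joined with copper thiophene-2-carboxylate (CuTC, NMP, 0 °C), a coupling that should tolerate hindered partners and retain both geometries; it comes back to the route at 9.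

Step 9. What may go wrong is too small a rate difference between the two enantiomers at this hindered ketone, or reduction by uncatalysed borane, which would erode the enantiomeric purity. The fallback is a classical resolution and sets out from 13. CF3CO2H/CH2Cl2 should cleave both esters to the racemic keto diacid F4. Crystallisation with 1-phenylethylamine (whichever enantiomer gives the less soluble salt of the wanted acid) should give the diastereomerically pure salt F5. Aqueous HCl should then liberate the single-enantiomer keto diacid F6. Re-esterification with tert-butyl 2,2,2-trichloroacetimidate (BF3·OEt2 cat.) should give the single-enantiomer diester F7. Substrate-controlled α-face reduction of F7 with NaBH4 (MeOH, 0 °C) comes back to the route at 14.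

Further compounds
F1 | step 7 | rac-di-tert-butyl (3S,4S)-3-methyl-4-(2-methylbut-3-en-2-yl)-5-oxo-3-(prop-2-en-1-yl)cyclohex-1-ene-1,2-dicarboxylate | O=C1CC(C(=O)OC(C)(C)C)=C(C(=O)OC(C)(C)C)[C@@](C)(CC=C)[C@@H]1C(C)(C)C=C
F2 | step 6 | tert-butyl (2Z)-2-iodo-3-methylhexa-2,5-dienoate | C=CC/C(C)=C(\I)C(=O)OC(C)(C)C
F3 | step 6 | tert-butyl (2Z,4Z)-4-(tert-butyldimethylsilyloxy)-6,6-dimethyl-2-(trimethylstannyl)octa-2,4,7-trienoate | C=CC(C)(C)/C=C(\O[Si](C)(C)C(C)(C)C)/C=C(\[Sn](C)(C)C)C(=O)OC(C)(C)C
F4 | step 9 | rac-(1S,2S,4aS,8aS)-5,5,8a-trimethyl-4-oxodecahydronaphthalene-1,2-dicarboxylic acid | O=C1C[C@H](C(=O)O)[C@H](C(=O)O)[C@@]2(C)CCCC(C)(C)[C@H]12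
F5 | step 9 | 1-phenylethylammonium hydrogen (1S,2S,4aS,8aS)-5,5,8a-trimethyl-4-oxodecahydronaphthalene-1,2-dicarboxylate (cation drawn without its configuration) | CC([NH3+])c1ccccc1.O=C1C[C@H](C(=O)O)[C@H](C(=O)[O-])[C@@]2(C)CCCC(C)(C)[C@H]12
F6 | step 9 | (1S,2S,4aS,8aS)-5,5,8a-trimethyl-4-oxodecahydronaphthalene-1,2-dicarboxylic acid, single enantiomer | O=C1C[C@H](C(=O)O)[C@H](C(=O)O)[C@@]2(C)CCCC(C)(C)[C@H]12
F7 | step 9 | di-tert-butyl (1S,2S,4aS,8aS)-5,5,8a-trimethyl-4-oxodecahydronaphthalene-1,2-dicarboxylate, single enantiomer | O=C1C[C@H](C(=O)OC(C)(C)C)[C@H](C(=O)OC(C)(C)C)[C@@]2(C)CCCC(C)(C)[C@H]12
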